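**Retrosynthetic overview**
1. The 14-membered ring is opened at C3–C4: a final Nozaki–Hiyama–Kishi closure of an E-vinyl iodide onto the C3 aldehyde sets C3.
2. The ε-lactone comes from 7-exo opening of an (11S,12S)-epoxide by the C16 acid (inverts C12, keeps C11–O); the epoxide comes from the C11 ketone by chelation-controlled reduction and mesylate closure.
3. The C9–C10 bond and 7E-alkene come from a Claisen rearrangement of the allyl vinyl ether made by methylenating the ester of a West acid with an East allylic alcohol.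
4. The West acid comes from (+)-limonene-1,2-diol (C1 and C12 bought) by ene-chlorination, oxidation and silyl enol ether ozonolysis; the East alcohol comes from pent-3-yn-1-ol.
5. Ring order: oxane (temporary acetal) → oxirane → oxepan-2-one → 14-membered carbocycle.

Assumption: cembrane-style numbering is used (C1 = CH bearing the acrylate, C3 = CHOH, C11 = CHOAc, C12 = C(Me)O); the target is read as (1R,3S,11S,12R,4E,7E).

**Route**

Step 1
Reactants: 1, (1S,2S,4R)-limonene-1,2-diol
Product: 2, (1S,2S,4R)-4-(3-chloroprop-1-en-2-yl)-1-methylcyclohexane-1,2-diol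
Conditions: Ca(OCl)2, CO2 (s), CH2Cl2/H2O, 0 °C
Reagents that add atoms: calcium hypochlorite, [Ca+2].[O-]Cl.[O-]Cl
Why: HOCl ene-type allylic chlorination of the only alkene gives the 2-(chloromethyl)vinyl group (a masked acrylate) without touching any stereocentre.

Step 2
Reactants: 2
Product: 3, (2S,5R)-5-(3-chloroprop-1-en-2-yl)-2-hydroxy-2-methylcyclohexan-1-one
Conditions: (COCl)2, DMSO, CH2Cl2, −78 °C; Et3N
Reagents that add atoms: none
Why: Swern oxidation converts only the secondary alcohol, giving the α-ketol with both stereocentres intact.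

Step 3
Reactants: 3
Product: 4, (3R,6S)-3-(3-chloroprop-1-en-2-yl)-6-methyl-1,6-bis(trimethylsilyloxy)cyclohex-1-ene
Conditions: TMSOTf (2.4 equiv), Et3N, CH2Cl2, 0 °C
Reagents that add atoms: TMSOTf, C[Si](C)(C)OS(=O)(=O)C(F)(F)F
Why: Soft enolisation; the ketone has a single enolisable α-carbon, so one silyl enol ether forms and the tertiary OH is capped at the same time.

Step 4
Reactants: 4
Product: 5, (2S,5S)-5-(3-chloroprop-1-en-2-yl)-6-methoxy-2-methyloxane-2-carboxylic acid (anomer mixture at C6)
Conditions: O3, CH2Cl2/MeOH, −78 °C (indicator end point); Me2S; then PPTS, MeOH, rt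
Reagents that add atoms: ozone, [O-][O+]=O; methanol, CO
Why: Ozonolysis of the electron-rich silyl enol ether (much faster than the chloromethyl alkene) cleaves C11–C2 to acid and aldehyde; the freed tertiary OH traps the aldehyde as a six-membered lactol, fixed as its methyl acetal (Fischer glycosidation).

Step 5
Reactants: 6, pent-3-yn-1-ol
Product: 7, (E)-4-iodopent-3-en-1-ol
Conditions: Cp2Zr(H)Cl (3 equiv), THF, 40 °C; then I2, 0 °C
Reagents that add atoms: iodine, II
Why: Syn-hydrozirconation (Schwartz) equilibrates Zr onto the methyl-bearing carbon, and iodinolysis with retention gives the E-vinyl iodide.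

Step 6
Reactants: 7
Product: 8, (E)-4-iodopent-3-enal
Conditions: Dess–Martin periodinane, NaHCO3, CH2Cl2, 0 °C; used crude
Reagents that add atoms: none
Why: Buffered Dess–Martin oxidation gives the β,γ-unsaturated aldehyde without isomerising it into conjugation.

Step 7
Reactants: 8; 9, isopropenylmagnesium bromide
Product: 10, rac-(5E)-6-iodo-2-methylhepta-1,5-dien-3-ol
Conditions: CeCl3, THF, −78 °C
Reagents that add atoms: none beyond reactant 9
Why: 1,2-addition of the low-basicity organocerium avoids enolisation; the carbinol centre is left racemic because it is destroyed in step 10.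

Step 8
Reactants: 5; 10
Product: 11, (5E)-6-iodo-2-methylhepta-1,5-dien-3-yl (2S,5S)-5-(3-chloroprop-1-en-2-yl)-6-methoxy-2-methyloxane-2-carboxylate
Conditions: 2,4,6-trichlorobenzoyl chloride, Et3N, THF; then 10, DMAP, toluene, rt
Reagents that add atoms: none
Why: Yamaguchi esterification joins the hindered α-alkoxy acid to the secondary allylic alcohol; the carbinol diastereomers converge in step 10.

Step 9
Reactants: 11
Product: 12, (2S,5S)-5-(3-chloroprop-1-en-2-yl)-2-(1-{[(5E)-6-iodo-2-methylhepta-1,5-dien-3-yl]oxy}ethenyl)-6-methoxy-2-methyloxane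
Conditions: Cp2TiMe2, toluene, 70 °C, dark
Reagents that add atoms: dimethyltitanocene, C[Ti](C)(C1C=CC=C1)C1C=CC=C1 (supplies C10 as CH2)
Why: Petasis methylenation of the only carbonyl gives the allyl vinyl ether; the non-Lewis-acidic reagent spares the acetal, allylic chloride and vinyl iodide.

Step 10 (key step)
Reactants: 12
Product: 13, (4E,7E)-1-[(2S,5S)-5-(3-chloroprop-1-en-2-yl)-6-methoxy-2-methyloxan-2-yl]-8-iodo-4-methylnona-4,7-dien-1-one
Conditions: toluene, 110 °C, sealed, trace Et3N (can be telescoped with step 9)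
Reagents that add atoms: none
Why: Claisen [3,3]-sigmatropic rearrangement through a chair with the C6 chain equatorial forms the C9–C10 bond and the 7E trisubstituted alkene and unveils the C11 ketone; no stereocentre is created.

Step 11
Reactants: 13
Product: 14, (1R,4E,7E)-1-[(2S,5S)-5-(3-chloroprop-1-en-2-yl)-6-methoxy-2-methyloxan-2-yl]-8-iodo-4-methylnona-4,7-dien-1-ol
Conditions: Zn(BH4)2, Et2O, −30 → 0 °C
Reagents that add atoms: none
Why: Chelation-controlled (Cram-cyclic) reduction: Zn bridges the ketone and oxane oxygens, the oxane ring shields one face, and hydride adds from the methyl face to give the (1R)-alcohol.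

Step 12
Reactants: 14
Product: 15, the C11 methanesulfonate of 14
Conditions: MsCl, Et3N, DMAP (cat.), CH2Cl2, 0 °C
Reagents that add atoms: methanesulfonyl chloride, CS(=O)(=O)Cl
Why: Sulfonylation of the only free hydroxyl prepares the epoxide closure; configuration is unchanged.

Step 13
Reactants: 15
Product: 16, 2-[(3S,6S)-6-[(1R,4E,7E)-8-iodo-1-(methanesulfonyloxy)-4-methylnona-4,7-dien-1-yl]-2-methoxy-6-methyloxan-3-yl]prop-2-enal
Conditions: NMO (5 equiv), KI (cat.), MeCN, 45 °C
Reagents that add atoms: N-methylmorpholine N-oxide, C[N+]1([O-])CCOCC1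
Why: Amine-oxide (Kornblum/Ganem-type) oxidation: iodide-assisted SN2 at the primary allylic chloride then elimination gives the enal; the neopentyl-like secondary mesylate is inert.

Step 14
Reactants: 16
Product: 17, the corresponding prop-2-enoic acid
Conditions: NaClO2, NaH2PO4, 2-methyl-2-butene, t-BuOH/H2O, 0 °C
Reagents that add atoms: sodium chlorite, [Na+].[O-]Cl=O
Why: Pinnick oxidation converts the enal to the acrylic acid while the scavenger protects the alkenes; mesylate and cyclic acetal survive pH ~4.

Step 15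
Reactants: 17
Product: 18, the lactol (2-hydroxyoxane) of 17
Conditions: 1 M HCl/THF (1:4), rt
Reagents that add atoms: water, O
Why: Hydrolysis of the glycoside-type methyl acetal frees the lactol; mesylate, vinyl iodide and acrylic acid tolerate dilute acid.

Step 16
Reactants: 18
Product: 19, (3R)-3-{2-[(2S,3S)-3-[(3E,6E)-7-iodo-3-methylocta-3,6-dien-1-yl]-2-methyloxiran-2-yl]ethyl}-5-methoxy-2-methylidenepent-4-enoic acid (enol ether E/Z mixture)
Conditions: Ph3P(CH2OMe)Cl, KHMDS (6 equiv), THF, −78 → 0 °C; pH 7 quench; used directly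
Reagents that add atoms: (methoxymethyl)triphenylphosphonium chloride, [Cl-].COC[P+](c1ccccc1)(c1ccccc1)c1ccccc1 (supplies C3)
Why: Wittig methoxymethylenation of the ring-opened lactol adds C3, and the liberated C12 alkoxide displaces the neighbouring mesylate (intramolecular SN2, inversion at C11) to give the trans-epoxide; the carboxylate form shields the acrylate from the ylide.

Step 17
Reactants: 19
Product: 20, (3R)-3-{2-[(2S,3S)-3-[(3E,6E)-7-iodo-3-methylocta-3,6-dien-1-yl]-2-methyloxiran-2-yl]ethyl}-2-methylidene-5-oxopentanoic acid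
Conditions: Hg(OAc)2, THF/H2O (10:1), 0 °C; then aq. KI
Reagents that add atoms: water, O
Why: Oxymercuration-type enol ether hydrolysis under neutral conditions unmasks the C3 aldehyde; the epoxide survives and no nucleophilic enol ether is left to attack it in step 18.

Step 18
Reactants: 20
Product: 21, (1S,4E,7E)-8-iodo-4-methyl-1-[(2R,5R)-2-methyl-6-methylidene-7-oxo-5-(2-oxoethyl)oxepan-2-yl]nona-4,7-dien-1-yl acetate
Conditions: TsOH (0.1 equiv), CH2Cl2 (5 mM), 0 °C → rt; then pyridine, Ac2O, DMAP (one pot)
Reagents that add atoms: acetic anhydride, CC(=O)OC(C)=O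
Why: Acid-catalysed 7-exo-tet, Markovnikov opening of the epoxide at tertiary C12 by the C16 acid with inversion gives the ε-lactone (12R) and leaves the original oxygen on C11 (11S); that alcohol is then acetylated.

Step 19
Reactants: 21
Product: 22, target
Conditions: CrCl2 (10 equiv), NiCl2 (cat.), DMSO/THF, 2 mM, rt
Reagents that add atoms: none
Why: Nozaki–Hiyama–Kishi macrocyclisation: the alkenylchromium from the E-vinyl iodide (geometry retained) adds to the aldehyde to close the 14-membered ring; C3 is set by substrate control from the rigid lactone, with 3S the required outcome but not predictable with confidence.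

**Compound list**
1 | (1S,2S,4R)-1-methyl-4-(prop-1-en-2-yl)cyclohexane-1,2-diol | C[C@]1(O)CC[C@@H](C(C)=C)C[C@@H]1O | starting material
2 | (1S,2S,4R)-4-(3-chloroprop-1-en-2-yl)-1-methylcyclohexane-1,2-diol | C[C@]1(O)CC[C@@H](C(CCl)=C)C[C@@H]1O | intermediate
3 | (2S,5R)-5-(3-chloroprop-1-en-2-yl)-2-hydroxy-2-methylcyclohexan-1-one | C[C@]1(O)CC[C@@H](C(CCl)=C)CC1=O | intermediate
4 | (3R,6S)-3-(3-chloroprop-1-en-2-yl)-6-methyl-1,6-bis(trimethylsilyloxy)cyclohex-1-ene | C[C@]1(O[Si](C)(C)C)CC[C@@H](C(CCl)=C)C=C1O[Si](C)(C)C | intermediate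
5 | (2S,5S)-5-(3-chloroprop-1-en-2-yl)-6-methoxy-2-methyloxane-2-carboxylic acid | C[C@@]1(C(O)=O)CC[C@@H](C(CCl)=C)C(OC)O1 | intermediate
6 | pent-3-yn-1-ol | CC#CCCO | starting material
7 | (E)-4-iodopent-3-en-1-ol | C/C(I)=C\CCO | intermediate
8 | (E)-4-iodopent-3-enal | C/C(I)=C\CC=O | intermediate
9 | isopropenylmagnesium bromide | CC(=C)[Mg]Br | starting material
10 | rac-(5E)-6-iodo-2-methylhepta-1,5-dien-3-ol | CC(=C)C(O)C/C=C(C)/I | intermediate
11 | ester of 5 with 10 (mixture at carbinol and anomeric carbons) | C[C@@]1(C(=O)OC(C/C=C(C)/I)C(C)=C)CC[C@@H](C(CCl)=C)C(OC)O1 | intermediate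
12 | allyl vinyl ether from 11 (C=O replaced by C=CH2) | C[C@@]1(C(=C)OC(C/C=C(C)/I)C(C)=C)CC[C@@H](C(CCl)=C)C(OC)O1 | intermediate
13 | (4E,7E)-1-[(2S,5S)-5-(3-chloroprop-1-en-2-yl)-6-methoxy-2-methyloxan-2-yl]-8-iodo-4-methylnona-4,7-dien-1-one | C[C@@]1(C(=O)CC/C(C)=C/C/C=C(C)/I)CC[C@@H](C(CCl)=C)C(OC)O1 | intermediate
14 | (1R)-alcohol from 13 | C[C@@]1([C@H](O)CC/C(C)=C/C/C=C(C)/I)CC[C@@H](C(CCl)=C)C(OC)O1 | intermediate
15 | mesylate of 14 | C[C@@]1([C@H](OS(C)(=O)=O)CC/C(C)=C/C/C=C(C)/I)CC[C@@H](C(CCl)=C)C(OC)O1 | intermediate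
16 | enal from 15 (CH2Cl → CHO) | C[C@@]1([C@H](OS(C)(=O)=O)CC/C(C)=C/C/C=C(C)/I)CC[C@@H](C(C=O)=C)C(OC)O1 | intermediate
17 | acrylic acid from 16 | C[C@@]1([C@H](OS(C)(=O)=O)CC/C(C)=C/C/C=C(C)/I)CC[C@@H](C(C(O)=O)=C)C(OC)O1 | intermediate
18 | lactol from 17 | C[C@@]1([C@H](OS(C)(=O)=O)CC/C(C)=C/C/C=C(C)/I)CC[C@@H](C(C(O)=O)=C)C(O)O1 | intermediate
19 | (11S,12S)-epoxy enol-ether acid | C[C@]1(O[C@H]1CC/C(C)=C/C/C=C(C)/I)CC[C@H](C=COC)C(=C)C(O)=O | intermediate
20 | (11S,12S)-epoxy aldehyde acid | C[C@]1(O[C@H]1CC/C(C)=C/C/C=C(C)/I)CC[C@H](CC=O)C(=C)C(O)=O | intermediate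
21 | acetoxy lactone aldehyde vinyl iodide | C=C1C(=O)O[C@@](C)([C@@H](OC(C)=O)CC/C(C)=C/C/C=C(C)/I)CC[C@@H]1CC=O | intermediate
22 | target | C=C1C(=O)O[C@]2(C)CC[C@@H]1C[C@H](O)/C(C)=C/C/C=C(\C)CC[C@@H]2OC(C)=O | target

**Totals**
Total steps: 19. Longest linear sequence: 16 (1 → 22 through steps 1–4 and 8–19).

**Three steps most likely to fail, with fallbacks**
- **Step 19 (macrocyclisation, C3 configuration).** The diastereoselectivity is not predictable and the yield may be modest. Fallback: oxidise the C3 alcohol mixture to the macrocyclic 4E-enone (MnO2) and set C3 by Luche reduction of the conformationally locked ring, so the centre is made by hydride delivery and not by C–C bond formation.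
- **Step 18 (7-membered lactone by epoxide opening).** Meinwald rearrangement or elimination may compete with the slower seven-ring closure. Fallback: switch to a retention strategy. Make the C12-epimeric ketol from (R)-carvone (alkaline H2O2 epoxidation trans to the isopropenyl group, LiAlH4, oxidation), carry it through the same sequence, and close the lactone by Yamaguchi acylation of the tertiary alcohol with no epoxide.
- **Step 16 (lactol Wittig with in-situ epoxide closure).** Risks are epimerisation at C1 in the open aldehyde and attack of the lactol alkoxide on the mesylate to give a bicyclic acetal. Fallback: insert C3 before ring cleavage by one-carbon ring expansion of ketone 3 (TMSCHN2, Lewis acid), so that ozonolysis of the seven-membered silyl enol ether gives the C3 aldehyde directly. It is then carried as a cyclic acetal, and the epoxide is closed separately with K2CO3.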